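**Retrosynthetic overview**
1. Target 10 ⇐ diol 9 (acetylation of the allylic OH) ⇐ cyclohexenone 8 (hydroxyl-directed C=O reduction).
2. Cyclohexenone 8 ⇐ cyclopentenyl α-ketol 7 by an α-ketol (acyloin) ring expansion: the benzoyloxy-bearing sp3 ring carbon shifts from the carbinol carbon to the side-chain carbonyl.
3. 7 ⇐ ethynyl carbinol 5 (alkyne → acetoxymethyl ketone) ⇐ enone 3 + ethynylmagnesium bromide 4.
4. 3 ⇐ trans-dibenzoate 2 (allylic oxidation) ⇐ cyclopentadiene 1 by an enantioselective anti-1,2-dibenzoyloxylation.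
5. Ring order: the five-membered ring comes from 1; the six-membered ring is formed once, in the expansion 7 → 8.

Assumption: cyclopentadiene monomer (cracked from its commercial dimer just before use) counts as a commercial starting material, and the iodane of step 1 is defined as the enantiomer that gives the (1R,2R) series (either one is available from the corresponding methyl lactate).

**Route**

Step 1
Reactants: 1 cyclopenta-1,3-diene
Product: 2 (1R,2R)-cyclopent-3-ene-1,2-diyl dibenzoate
Conditions: the appropriate ArI(OBz)2 enantiomer (lactate-derived aryl-λ3-iodane dibenzoate, 1.0 equiv), BF3·OEt2 (20 mol%), CH2Cl2, −78 °C, 1 in excess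
Reagents that add atoms: dimethyl 2,2'-{[2-(dibenzoyloxy-λ3-iodanyl)-1,3-phenylene]bis(oxy)}dipropanoate (C2-symmetric; hand not drawn), COC(=O)C(C)Oc1cccc(OC(C)C(=O)OC)c1I(OC(=O)c1ccccc1)OC(=O)c1ccccc1
Why: Proposed new method: an enantioselective Prévost-type anti-1,2-dibenzoyloxylation of a cyclic 1,3-diene by a C2-symmetric chiral aryl-λ3-iodane – the I(III) centre adds to one face of a terminal diene carbon, benzoate attacks the allylic carbon anti, the neighbouring benzoate displaces ArI to give a cis-fused dioxolanylium ion, and a second benzoate opens this at the allylic carbon with inversion, which gives the trans (1R,2R) dibenzoate and sets both stereocentres; the closest known reactions are the Prévost reaction and the chiral iodine(III) dioxygenation (diacetoxylation) of styrenes.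

Step 2
Reactants: 2 (1R,2R)-cyclopent-3-ene-1,2-diyl dibenzoate
Product: 3 (4R,5S)-4,5-bis(benzoyloxy)cyclopent-2-en-1-one
Conditions: Mn(OAc)3·2H2O (10 mol%), t-BuOOH (5 equiv, decane), 3 Å MS, EtOAc, rt
Reagents that add atoms: tert-butyl hydroperoxide, CC(C)(C)OO
Why: Radical allylic C–H oxidation (Mn(III)/t-BuOOH) of the only CH2 group gives the enone; oxygen capture at either end of the allyl radical gives the same enantiomer of 3 because the trans-dibenzoate unit is locally C2-symmetric, and the neutral conditions leave the benzoates and both stereocentres untouched.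

Step 3
Reactants: 3 (4R,5S)-4,5-bis(benzoyloxy)cyclopent-2-en-1-one; 4 ethynylmagnesium bromide
Product: 5 (1S,4R,5S)-4,5-bis(benzoyloxy)-1-ethynylcyclopent-2-en-1-ol
Conditions: LaCl3·2LiCl (cat.), THF, −78 °C; then H2O
Reagents that add atoms: none
Why: 1,2-Addition of a weakly basic alkynyl Grignard reagent to the activated ketone is faster than attack on the benzoates at −78 °C and occurs anti to the adjacent C5 benzoate (Felkin–Anh control), which sets C1 with its OH cis to the C5 benzoate.

Step 4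
Reactants: 5 (1S,4R,5S)-4,5-bis(benzoyloxy)-1-ethynylcyclopent-2-en-1-ol
Product: 7 2-[(1R,4R,5S)-4,5-bis(benzoyloxy)-1-hydroxycyclopent-2-en-1-yl]-2-oxoethyl acetate, via dihydroxy ketone 6 (not isolated)
Conditions: PhI(OCOCF3)2, MeCN–H2O (9:1), 0 °C → rt; then Ac2O, pyridine, 0 °C
Reagents that add atoms: water, O; acetic anhydride, CC(=O)OC(C)=O
Why: Iodine(III) oxidation of an ethynyl carbinol to the dihydroxyacetone unit (Kita oxidation, as used for corticoid side chains; the two new oxygens come from water) is followed by selective acetylation of the primary hydroxyl, the tertiary one being too hindered; no stereocentre is involved.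

Step 5
Reactants: 7 2-[(1R,4R,5S)-4,5-bis(benzoyloxy)-1-hydroxycyclopent-2-en-1-yl]-2-oxoethyl acetate
Product: 8 (4R,5S,6S)-6-(acetoxymethyl)-4,5-bis(benzoyloxy)-6-hydroxycyclohex-2-en-1-one
Conditions: Sc(OTf)3 (10 mol%), ClCH2CH2Cl, 50 °C
Reagents that add atoms: none
Why: α-Ketol (acyloin) rearrangement with ring expansion, the reaction type of the D-homoannulation of 17α-hydroxy-20-ketosteroids: in the Sc chelate of the tertiary OH and the side-chain C=O (the cis benzoate can bind as a third donor and twist the ketone towards the sp3 carbon) the benzoyloxy-bearing ring carbon shifts with retention onto the carbonyl carbon on the face of the tertiary OH, which puts the new tertiary OH cis to the adjacent benzoate, and the conjugated six-membered enone is the thermodynamic sink (a ketol from the competing vinyl shift can reach the same enone by a second acyloin shift of the CH2OAc group).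

Step 6
Reactants: 8 (4R,5S,6S)-6-(acetoxymethyl)-4,5-bis(benzoyloxy)-6-hydroxycyclohex-2-en-1-one
Product: 9 [(1R,2S,5R,6S)-5,6-bis(benzoyloxy)-1,2-dihydroxycyclohex-3-en-1-yl]methyl acetate
Conditions: Me4NBH(OAc)3, MeCN–AcOH (1:1), −30 → 0 °C
Reagents that add atoms: none
Why: Hydroxyl-directed reduction (Evans–Saksena type): the tertiary OH exchanges onto boron and delivers hydride intramolecularly to its own face of the ketone, which gives the 1,2-trans (anti) diol by 1,2-reduction and leaves the esters alone.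

Step 7
Reactants: 9 [(1R,2S,5R,6S)-5,6-bis(benzoyloxy)-1,2-dihydroxycyclohex-3-en-1-yl]methyl acetate
Product: 10 [(1R,2S,5R,6S)-2-acetoxy-5,6-bis(benzoyloxy)-1-hydroxycyclohex-3-en-1-yl]methyl acetate
Conditions: Ac2O, pyridine, DMAP (cat.), CH2Cl2, 0 °C
Reagents that add atoms: acetic anhydride, CC(=O)OC(C)=O
Why: Acetylation (DMAP-catalysed acyl transfer) of the secondary allylic alcohol; the hindered tertiary alcohol does not react and no stereocentre changes.

**Compound list**
1 | cyclopenta-1,3-diene | C1C=CC=C1 | starting material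
2 | (1R,2R)-cyclopent-3-ene-1,2-diyl dibenzoate (trans) | C1C=C[C@@H](OC(=O)c2ccccc2)[C@@H]1OC(=O)c1ccccc1 | intermediate
3 | (4R,5S)-4,5-bis(benzoyloxy)cyclopent-2-en-1-one (4,5-trans) | O=C1C=C[C@@H](OC(=O)c2ccccc2)[C@@H]1OC(=O)c1ccccc1 | intermediate
4 | ethynylmagnesium bromide | C#C[Mg]Br | starting material
5 | (1S,4R,5S)-4,5-bis(benzoyloxy)-1-ethynylcyclopent-2-en-1-ol (1-OH cis to 5-OBz) | C#C[C@@]1(O)C=C[C@@H](OC(=O)c2ccccc2)[C@@H]1OC(=O)c1ccccc1 | intermediate
6 | 1-[(1R,4R,5S)-4,5-bis(benzoyloxy)-1-hydroxycyclopent-2-en-1-yl]-2-hydroxyethan-1-one | OCC(=O)[C@@]1(O)C=C[C@@H](OC(=O)c2ccccc2)[C@@H]1OC(=O)c1ccccc1 | intermediate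
7 | 2-[(1R,4R,5S)-4,5-bis(benzoyloxy)-1-hydroxycyclopent-2-en-1-yl]-2-oxoethyl acetate | CC(=O)OCC(=O)[C@@]1(O)C=C[C@@H](OC(=O)c2ccccc2)[C@@H]1OC(=O)c1ccccc1 | intermediate
8 | (4R,5S,6S)-6-(acetoxymethyl)-4,5-bis(benzoyloxy)-6-hydroxycyclohex-2-en-1-one (6-OH cis to 5-OBz) | CC(=O)OC[C@@]1(O)C(=O)C=C[C@@H](OC(=O)c2ccccc2)[C@@H]1OC(=O)c1ccccc1 | intermediate
9 | [(1R,2S,5R,6S)-5,6-bis(benzoyloxy)-1,2-dihydroxycyclohex-3-en-1-yl]methyl acetate (1,2-trans diol) | CC(=O)OC[C@@]1(O)[C@@H](O)C=C[C@@H](OC(=O)c2ccccc2)[C@@H]1OC(=O)c1ccccc1 | intermediate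
10 | [(1R,2S,5R,6S)-2-acetoxy-5,6-bis(benzoyloxy)-1-hydroxycyclohex-3-en-1-yl]methyl acetate | CC(=O)OC[C@@]1(O)[C@@H](OC(C)=O)C=C[C@@H](OC(=O)c2ccccc2)[C@@H]1OC(=O)c1ccccc1 | target

**Totals and risks**
Total step count: 7. Longest linear sequence: 7 steps (1 → 10).

Step 1 (the proposed new step) is the most uncertain. The diene may give 1,4-adducts, may polymerise under the Lewis acid, or may give low ee. The fallback uses known chemistry, sets out from 1 and comes back at 2. Jacobsen (salen)Mn-catalysed epoxidation of 1 gives (1S,5R)-6-oxabicyclo[3.1.0]hex-2-ene F1. Benzoic acid opens this vinyl epoxide at the allylic carbon with inversion to (1R,5R)-5-hydroxycyclopent-2-en-1-yl benzoate F2, whose ee is raised by crystallisation. Benzoylation with BzCl and pyridine then gives 2.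

Step 5 may stop at the non-conjugated ketol from the vinyl shift, or the allylic benzoates may ionise under the Lewis acid. The fallback changes the migrating group's electronics by swapping the benzoates for silyl ethers; it sets out from 5 and comes back at 8. K2CO3 in MeOH removes the benzoates to give (1S,4R,5S)-1-ethynylcyclopent-2-ene-1,4,5-triol F3. TBSCl and imidazole silylate the two secondary hydroxyls to (1S,4R,5S)-4,5-bis(tert-butyldimethylsilyloxy)-1-ethynylcyclopent-2-en-1-ol F4. The oxidation and acetylation of step 4 then lead, through 1-[(1R,4R,5S)-4,5-bis(tert-butyldimethylsilyloxy)-1-hydroxycyclopent-2-en-1-yl]-2-hydroxyethan-1-one F5, to 2-[(1R,4R,5S)-4,5-bis(tert-butyldimethylsilyloxy)-1-hydroxycyclopent-2-en-1-yl]-2-oxoethyl acetate F6. The migrating sp3 carbon now carries a donor silyloxy group and no ionisable allylic ester is present, so the acyloin ring expansion should give (4R,5S,6S)-6-(acetoxymethyl)-4,5-bis(tert-butyldimethylsilyloxy)-6-hydroxycyclohex-2-en-1-one F7. HF·pyridine frees (4R,5S,6S)-6-(acetoxymethyl)-4,5,6-trihydroxycyclohex-2-en-1-one F8, and BzCl with pyridine benzoylates its two secondary hydroxyls to give 8.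

Step 6 depends on a hindered tertiary OH directing the hydride; undirected axial attack would give the cis-diol epimer. The fallback makes that epimer on purpose and inverts it; it sets out from 8 and comes back at 10, bypassing 9. Luche reduction (NaBH4, CeCl3, MeOH, −78 °C) gives [(1R,2R,5R,6S)-5,6-bis(benzoyloxy)-1,2-dihydroxycyclohex-3-en-1-yl]methyl acetate F9. A Mitsunobu reaction with acetic acid (PPh3, DIAD) inverts this allylic carbinol and installs the acetate in the same operation, giving 10; the cis tertiary OH cannot close an epoxide.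

**Further compounds**
F1 | step 1 | (1S,5R)-6-oxabicyclo[3.1.0]hex-2-ene | C1C=C[C@@H]2O[C@H]12
F2 | step 1 | (1R,5R)-5-hydroxycyclopent-2-en-1-yl benzoate | C1C=C[C@@H](OC(=O)c2ccccc2)[C@@H]1O
F3 | step 5 | (1S,4R,5S)-1-ethynylcyclopent-2-ene-1,4,5-triol | C#C[C@@]1(O)C=C[C@@H](O)[C@@H]1O
F4 | step 5 | (1S,4R,5S)-4,5-bis(tert-butyldimethylsilyloxy)-1-ethynylcyclopent-2-en-1-ol | C#C[C@@]1(O)C=C[C@@H](O[Si](C)(C)C(C)(C)C)[C@@H]1O[Si](C)(C)C(C)(C)C
F5 | step 5 | 1-[(1R,4R,5S)-4,5-bis(tert-butyldimethylsilyloxy)-1-hydroxycyclopent-2-en-1-yl]-2-hydroxyethan-1-one | OCC(=O)[C@@]1(O)C=C[C@@H](O[Si](C)(C)C(C)(C)C)[C@@H]1O[Si](C)(C)C(C)(C)C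
F6 | step 5 | 2-[(1R,4R,5S)-4,5-bis(tert-butyldimethylsilyloxy)-1-hydroxycyclopent-2-en-1-yl]-2-oxoethyl acetate | CC(=O)OCC(=O)[C@@]1(O)C=C[C@@H](O[Si](C)(C)C(C)(C)C)[C@@H]1O[Si](C)(C)C(C)(C)C
F7 | step 5 | (4R,5S,6S)-6-(acetoxymethyl)-4,5-bis(tert-butyldimethylsilyloxy)-6-hydroxycyclohex-2-en-1-one | CC(=O)OC[C@@]1(O)C(=O)C=C[C@@H](O[Si](C)(C)C(C)(C)C)[C@@H]1O[Si](C)(C)C(C)(C)C
F8 | step 5 | (4R,5S,6S)-6-(acetoxymethyl)-4,5,6-trihydroxycyclohex-2-en-1-one | CC(=O)OC[C@@]1(O)C(=O)C=C[C@@H](O)[C@@H]1O
F9 | step 6 | [(1R,2R,5R,6S)-5,6-bis(benzoyloxy)-1,2-dihydroxycyclohex-3-en-1-yl]methyl acetate | CC(=O)OC[C@@]1(O)[C@H](O)C=C[C@@H](OC(=O)c2ccccc2)[C@@H]1OC(=O)c1ccccc1
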